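- At early times, at 3.00 h, the fed runs read 1% and 1% against a scatter of 1.5 percentage points, so I reckon from their ends.

| flask | free monomer | initiator | remark | time |
|---|---|---|---|---|
| maple | 0.050 M (fed, over 15 h) | 0.25 mol% | run made earlier; the fed solution adds 0.20 times the starting volume |  |
| birch | 0.050 M (fed, over 15 h) | 1 mol% | run made earlier; the fed solution adds 0.20 times the starting volume |  |
| summer | 0.050 M (fed, over 15 h) | 0.5 mol% | the fed solution adds 0.20 times the starting volume | 15 h |
| spring | 0.050 M | 0.5 mol% | everything together at the start, the whole solution of free monomer included, so that from the start the volume is larger by 0.20 times the starting volume | 5.0 h |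

| maple: time / h | maple: monomer in chains / % | birch: time / h | birch: monomer in chains / % |
|---|---|---|---|
| 1.33 | 0 | 1.33 | 3 |
| 2.00 | 3 | 2.00 | 1 |
| 3.00 | 1 | 3.00 | 1 |
| 5.00 | 4 | 5.00 | 7 |
| 10.0 | 9 | 10.0 | 24 |
| 15.0 | 16 | 15.0 | 44 |

(readings scatter by 1.5 percentage points)

- amounts are per litre of the starting volume; all of the dose is in the solution fed
- percentages count the whole charge, also what has not yet gone in

1. the winner by amount of monomer in chains, in percent of the free monomer charged; "neither" if no more than 2 percentage points parts them (summer / spring / neither)
2. how much monomer in chains is there at the end, in percent of the free monomer charged: summer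
3. how much monomer in chains is there at the end, in percent of the free monomer charged: spring

- I fold the givens into one number: X, a rate constant per c_initiator, times c_initiator, times time. It is a pseudo-first-order count of e-folds of free monomer.
- A flask charged at once then holds 1 − exp(−X) in chains, and a steady feed holds 1 − (1 − exp(−X))/X.
- The fits in the forecast give X = 0.36 for maple and 1.3 for birch. Per unit of loading, maple stands at 1.11 times birch, so I let X follow the loading.
- I test that one number. Birch's X, scaled to 10.0 h, gives 22.1%, and the reading is 24%.
- Averaging the two runs per loading, I take X = 0.685 for summer, the count of e-folds, which gives 27.6%.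
- Spring has a shorter time and its full volume from the start, so its X is 0.209, which gives 18.9%.
- In my reckoning summer leads spring by 8.7 points, beyond the margin of 2 points.
- The forecast says 27% for summer and 19% for spring: “Summer still likely wins.”
- The flasks give 28.3% for summer and 24.0% for spring, so summer wins.

    free monomer + initiator → living end + monomer in chains (k = 74.0 /M/h)
    free monomer + living end → monomer in chains + living end, rate k2*[living end]*[free monomer] (k = 330 /M/h)
    monomer in chains → over-reaction product (k = 0.0610 /h)

- Spring's X promised 18.9%, and the flask holds 24.0%. By 5.00 h spring's initiator stands at 0% and its living end at 2.08 × 10⁻⁴ M. The running short of initiator is the main reason for spring's figure: with initiator held at its charge, spring reaches 74.0%. A further flask, spring with 2 mol% of initiator, has X = 0.837, which promises 56.7%, and it holds 61.2%.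

The earlier runs and the new flask were generated by integration from invented constants; scatter was added.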